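## The problem

Compound 18 is a bibenzyl. A 3-hydroxy-5-methoxyphenyl ring (ring A) and a tetrasubstituted phenol (ring B) are joined by a CH2CH2 bridge, and ring B also carries two 4-hydroxybenzyl groups. There is no stereocentre and no ring has to be made, because all four benzene rings can be bought; the task is to join them at the right positions. The difficulty lies in ring B, whose four substituents are contiguous: 4-hydroxybenzyl, the bridge, the second 4-hydroxybenzyl, then the hydroxyl. The bridge carbon therefore sits between two benzyl groups at the most crowded position of the ring. Four phenolic hydroxyls must stay distinct from the one methyl ether of ring A, so protecting groups that need ether-cleaving Lewis acids are excluded, and ring A has to be desymmetrised (OH versus OMe) early. The free polyphenol is electron-rich and its two diarylmethane CH2 groups are doubly benzylic, so nitration, radical bromination and strong acid belong at the start, on simple intermediates. The structural feature that allows a short assembly is the bridge itself: an ethylene unit bonded to two different aryl groups is the 1,2-diarylation product of a vinyl group. Both aryl–carbon bonds can therefore come from one three-component reaction of a vinyl donor, a ring B nucleophile and a ring A electrophile.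

## Retrosynthesis

**18 back to 17 and 16.** The three O–benzyl bonds of 17 are cut last, since hydrogenolysis leaves the aryl methyl ether, the diarylmethanes and the bibenzyl alone. In 17 one bridge CH2 is traced back to a CH–B(pin) carbon and the ring B phenol to its triisopropylsilyl ether, giving boronic ester 16. The forward step asks one fluoride reagent to replace the benzylic C–B bond by C–H and to remove the silyl group. The boron-bearing carbon of 16 is the only stereocentre in the whole route; it is formed racemic and erased here.

**16 back to 9, 13 and 12 (key disconnection).** Both bridge-to-arene bonds are cut, leaving ring B bromide 9, vinylboronic ester 13 and ring A triflate 12.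
- Neighbouring cuts were weighed. A Wittig route needs a 2,6-dibenzylbenzaldehyde and a ring A phosphonium salt, each with an added carbon. A Sonogashira route asks palladium to insert into the doubly flanked C–Br bond of 9. Joining the rings one bond at a time costs extra steps.
- The conjunctive coupling brings both bridge carbons in as bought 13. It forms the crowded ring B–C bond by aryl migration from boron to carbon, not at a palladium centre.
- The roles follow from this. Hindered ring B is the nucleophile (aryllithium 14, then ate complex 15). Unhindered ring A is the triflate that undergoes oxidative addition.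
- The forward reaction must make the 1,2-metallate shift outrun direct Suzuki transfer. That calls for halide-free conditions and a bisphosphine ligand.

**9 back to 7 and 8.** The two CH2–aryl bonds of the arms are cut to bis(bromomethyl)arene 7 and two molecules of bought boronic acid 8. A benzylic Suzuki coupling is preferred to Friedel–Crafts benzylation because it cannot scramble positions on the electron-rich rings. Palladium should also insert into benzylic C–Br bonds much faster than into the aryl C–Br bond between two ortho substituents, which has to survive for the key step.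

**7 back to 6 and 5.** The two C–Br bonds come from radical bromination of the methyl groups of 6. This step dictates the ring B protecting group. A benzyl ether would be attacked at its own OCH2 under NBS, so the phenol 5 is carried as a triisopropylsilyl ether. That group has no reactive C–H, tolerates phosphate base, t-BuLi at −78 °C and palladium, and falls off in the fluoride step that removes boron.

**5 back to 3, 2 and 1.** The phenol oxygen is traced through diazonium salt 4 to aniline 3, nitroarene 2 and bought 2-bromo-1,3-dimethylbenzene 1. This puts bromine, both future arms and the oxygen on ring B in the correct 1,2,3,4-relationship. Nitration of 1 is directed by both methyl groups to C4, and the bromine that later becomes the nucleophilic site is present from the start.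

**12 back to 11 and 10.** The triflate is cut to phenol 11, and its benzyl ether to bought 5-methoxyresorcinol 10. The methyl ether of the target is purchased, not made. The price is a statistical monobenzylation of a cheap symmetric diol.

## Roads not taken

**Alternative 1: gold-catalysed furan–yne benzannulation with an excisable ether tether.**
- **Cut and key step.** Ring B itself is taken apart into a 2,3-disubstituted furan and a terminal alkyne held together by an ether between two secondary carbinols, precursor A1. With Ph3PAuNTf2 the furan and alkyne should combine to the 1,3-dihydroisobenzofuran-4-ol A2, the furan oxygen ending as the phenolic hydroxyl. Hydrogenolysis of the two benzylic C–O bonds of the tether together with the benzyl ethers would then give 18.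
- **Merits.** The ring B substitution pattern is fixed by construction, not by the regiochemistry of a nitration. The endgame is one hydrogenation, against two steps in the chosen plan.
- **Weak points.** A1 is an ether of two secondary alcohols and is hard to make. One of its C–O bonds is both benzylic and propargylic and is prone to ionise under Lewis-acidic monovalent gold. A1 is a diastereomer mixture. The arene-forming step would run with a furan lacking a 5-substituent and with a doubly substituted tether. The tether C–O bond at the crowded position is only singly benzylic and may resist hydrogenolysis.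
- **Comparison.** The chosen plan offsets its less elegant ring B preparation by using only bought rings. Its one demanding C–C bond formation uses three partners made in six, two and zero steps.

**Alternative 2: Catellani double ortho-benzylation with ipso Heck coupling.**
- **Cut and key step.** Both arm CH2–ring B bonds and the ring B–bridge bond are made in one pot. The components are 1-(benzyloxy)-3-iodobenzene A3, two equivalents of 4-(benzyloxy)benzyl chloride A4 and the ring A styrene A5, under Pd(OAc)2, tri(2-furyl)phosphine, norbornene and Cs2CO3. The product is stilbene A6, and a single hydrogenation would reduce the alkene and remove four benzyl groups.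
- **Merits.** This is the shortest road by a wide margin, about four steps against eleven. The chosen plan cannot match it in step economy, and it needs no boron removal.
- **Weak points.** The two ortho positions of A3 are unequal. One lies between iodine and the benzyloxy group, and palladation there is disfavoured, so a meta-substituted iodide may stop after one benzylation. Benzyl chlorides can also react with palladium, with norbornene or with A5 outside the intended order.
- **Comparison.** The chosen plan offsets its length by fixing the site of every C–C bond with a pre-installed bromide or triflate, not with relative rates of C–H palladation. A stilbene of this kind also stays within reach as a fallback from 16.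

**Alternative 3: biomimetic cycloaromatisation of a diketo-dioxinone to ring A.**
- **Cut and key step.** A ring A bond is cut. Triethylamine would cyclise diketo-dioxinone A7 by aldol attack of the dioxinone C5 on the distal ketone and dehydration, giving benzodioxinone A8. Then come O-methylation of the free hydroxyl, opening of the dioxinone, decarboxylation and debenzylation.
- **Merits.** The two ring A oxygens are differentiated by construction. This is better than the statistical monobenzylation of the chosen plan.
- **Weak points.** It builds the one ring that is cheapest to buy. It adds four steps after the key step. A7 already contains the ring B–CH2CH2 bond at the crowded position, so the central problem is moved to an earlier, unspecified step instead of being solved.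
- **Comparison.** The chosen plan offsets its statistical step by placing it on an inexpensive diol two steps from the coupling, and it solves the ring B–bridge bond directly.

Key step: step 9

## Route

Step 1
Reactants: 1 2-bromo-1,3-dimethylbenzene
Product: 2 2-bromo-1,3-dimethyl-4-nitrobenzene
Conditions: fuming HNO3, AcOH, rt to 80 °C
Reagents that add atoms: nitric acid, O[N+](=O)[O-]
Why: Electrophilic aromatic nitration; C4 is ortho to one methyl group and para to the other, whereas C5 is meta to both, so mononitration should go to C4.

Step 2
Reactants: 2 2-bromo-1,3-dimethyl-4-nitrobenzene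
Product: 3 3-bromo-2,4-dimethylaniline
Conditions: Fe, AcOH, EtOH, 70 °C
Reagents that add atoms: none
Why: Béchamp-type reduction of the nitro group by Fe in acetic acid; dissolving-metal conditions leave the aryl bromide untouched, which catalytic hydrogenation might not.

Step 3
Reactants: 3 3-bromo-2,4-dimethylaniline
Product: 5 3-bromo-2,4-dimethylphenol, via arenediazonium hydrogensulfate 4 (not isolated)
Conditions: NaNO2, aq. H2SO4, 0 °C; then added to aq. H2SO4, 100 °C
Reagents that add atoms: water, O (the phenol oxygen); sodium nitrite, O=N[O-].[Na+] (second nitrogen of 4 only, lost as N2)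
Why: Diazotisation followed by thermal hydrolysis of the diazonium salt; the strongly acidic medium suppresses azo coupling with the product phenol and cyclisation of the ortho-methyl diazonium ion.

Step 4
Reactants: 5 3-bromo-2,4-dimethylphenol
Product: 6 (3-bromo-2,4-dimethylphenoxy)triisopropylsilane
Conditions: TIPSCl, imidazole, DMF, 40 °C
Reagents that add atoms: chlorotriisopropylsilane, CC(C)[Si](Cl)(C(C)C)C(C)C
Why: Silylation of a phenol with a silyl chloride and imidazole; the triisopropylsilyl ether has no benzylic C–H for step 5 and should survive phosphate base, t-BuLi at −78 °C and palladium.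

Step 5
Reactants: 6 (3-bromo-2,4-dimethylphenoxy)triisopropylsilane
Product: 7 [3-bromo-2,4-bis(bromomethyl)phenoxy]triisopropylsilane
Conditions: NBS (about 2 equiv), AIBN (cat.), PhCF3, 80 °C
Reagents that add atoms: N-bromosuccinimide, O=C1CCC(=O)N1Br
Why: Wohl–Ziegler bromination; the first bromine slows a second abstraction at the same carbon, so about two equivalents should place one bromine on each methyl group, and the non-polar medium with initiator favours the radical chain over ring bromination.

Step 6
Reactants: 7 [3-bromo-2,4-bis(bromomethyl)phenoxy]triisopropylsilane; 8 4-(benzyloxy)phenylboronic acid (slight excess over 2 equiv)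
Product: 9 {2,4-bis[4-(benzyloxy)benzyl]-3-bromophenoxy}triisopropylsilane
Conditions: Pd(OAc)2 (cat.), PPh3, K3PO4, toluene, 80 °C
Reagents that add atoms: none
Why: Suzuki–Miyaura coupling of benzylic bromides with an arylboronic acid; zerovalent palladium bearing PPh3 inserts into benzylic C–Br bonds far faster than into an aryl C–Br bond flanked by two ortho substituents, so the ring bromide should be kept.

Step 7
Reactants: 10 5-methoxybenzene-1,3-diol (5-methoxyresorcinol, in excess)
Product: 11 3-(benzyloxy)-5-methoxyphenol
Conditions: BnBr (limiting), K2CO3, acetone, reflux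
Reagents that add atoms: benzyl bromide, BrCc1ccccc1
Why: Williamson ether synthesis; monoalkylation of the symmetric diol is statistical and is biased by using 10 in excess, the unreacted diol being recoverable by extraction.

Step 8
Reactants: 11 3-(benzyloxy)-5-methoxyphenol
Product: 12 3-(benzyloxy)-5-methoxyphenyl trifluoromethanesulfonate
Conditions: Tf2O, pyridine, CH2Cl2, 0 °C
Reagents that add atoms: trifluoromethanesulfonic anhydride, O=S(=O)(OS(=O)(=O)C(F)(F)F)C(F)(F)F
Why: O-Sulfonylation of a phenol; it gives the unhindered aryl triflate needed as electrophile in step 9.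

Step 9
Reactants: 9 {2,4-bis[4-(benzyloxy)benzyl]-3-bromophenoxy}triisopropylsilane; 13 4,4,5,5-tetramethyl-2-vinyl-1,3,2-dioxaborolane (vinylboronic acid pinacol ester); 12 3-(benzyloxy)-5-methoxyphenyl trifluoromethanesulfonate
Product: 16 racemic 2-{1-[2,6-bis[4-(benzyloxy)benzyl]-3-(triisopropylsilyloxy)phenyl]-2-[3-(benzyloxy)-5-methoxyphenyl]ethyl}-4,4,5,5-tetramethyl-1,3,2-dioxaborolane, via aryllithium 14 (not isolated), via lithium aryl(vinyl)boronate complex 15 (not isolated)
Conditions: t-BuLi (2 equiv), Et2O, −78 °C; 13, −78 °C to rt; solvent exchange to THF; KOTf, 12, Pd(OAc)2 (cat.), MandyPhos [1,1'-bis(diphenylphosphino)-2,2'-bis(α-(dimethylamino)benzyl)ferrocene, either enantiomer] (cat.), 60 °C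
Reagents that add atoms: none
Why: Bromine–lithium exchange of 9 gives aryllithium 14, which adds to the boron of 13 to form the four-coordinate ate complex 15. Zerovalent palladium, formed from Pd(OAc)2 and the bisphosphine, inserts into the C–O bond of 12; the resulting cationic aryl complex of divalent palladium binds the vinyl group of 15 and induces a 1,2-shift of the ring B aryl from boron to the α-carbon while palladium bonds to the β-carbon, and reductive elimination forms the ring A–CH2 bond. The closest known reaction type is the palladium-catalysed conjunctive cross-coupling of aryl(vinyl)boron ate complexes with aryl triflates. No ring closes. The boron-bearing carbon is a new stereocentre, formed without need for control and removed in step 10, so the ligand configuration is immaterial. The step needs the metallate shift to outrun direct Suzuki transfer of the vinyl or aryl group; the ferrocenyl bisphosphine, the triflate leaving group and removal of bromide as KBr by KOTf secure this. Regiochemistry is fixed by the roles: the migrating ring B aryl ends on the boron-bearing carbon and the electrophilic ring A on the terminal carbon. The crowded ring B–C bond is thus made by migration from boron and not at palladium, which is why the 2,6-dibenzyl arene is the nucleophile.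

Step 10
Reactants: 16 racemic 2-{1-[2,6-bis[4-(benzyloxy)benzyl]-3-(triisopropylsilyloxy)phenyl]-2-[3-(benzyloxy)-5-methoxyphenyl]ethyl}-4,4,5,5-tetramethyl-1,3,2-dioxaborolane
Product: 17 2,4-bis[4-(benzyloxy)benzyl]-3-{2-[3-(benzyloxy)-5-methoxyphenyl]ethyl}phenol
Conditions: TBAF·3H2O (excess), toluene, 80 °C
Reagents that add atoms: none
Why: Fluoride-promoted protodeboronation of a benzylic boronic ester: fluoride adds to boron, the benzylic C–B bond is cleaved with protonation by water, and the same reagent cleaves the aryl silyl ether; the racemic centre becomes a CH2 group.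

Step 11
Reactants: 17 2,4-bis[4-(benzyloxy)benzyl]-3-{2-[3-(benzyloxy)-5-methoxyphenyl]ethyl}phenol
Product: 18 3-[2-(3-hydroxy-5-methoxyphenyl)ethyl]-2,4-bis(4-hydroxybenzyl)phenol
Conditions: H2 (1 atm), Pd/C, EtOAc/MeOH, rt
Reagents that add atoms: none
Why: Catalytic hydrogenolysis of three benzyl aryl ethers; the aryl methyl ether, the diarylmethane C–C bonds and the bibenzyl bridge are inert under these conditions.

## Compound list

1 | 2-bromo-1,3-dimethylbenzene | Cc1cccc(C)c1Br | starting material
2 | 2-bromo-1,3-dimethyl-4-nitrobenzene | Cc1ccc([N+](=O)[O-])c(C)c1Br | intermediate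
3 | 3-bromo-2,4-dimethylaniline | Cc1ccc(N)c(C)c1Br | intermediate
4 | 3-bromo-2,4-dimethylbenzenediazonium hydrogensulfate (not isolated) | Cc1ccc([N+]#N)c(C)c1Br.OS(=O)(=O)[O-] | intermediate
5 | 3-bromo-2,4-dimethylphenol | Cc1ccc(O)c(C)c1Br | intermediate
6 | (3-bromo-2,4-dimethylphenoxy)triisopropylsilane | Cc1ccc(O[Si](C(C)C)(C(C)C)C(C)C)c(C)c1Br | intermediate
7 | [3-bromo-2,4-bis(bromomethyl)phenoxy]triisopropylsilane | BrCc1ccc(O[Si](C(C)C)(C(C)C)C(C)C)c(CBr)c1Br | intermediate
8 | 4-(benzyloxy)phenylboronic acid | OB(O)c1ccc(OCc2ccccc2)cc1 | starting material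
9 | {2,4-bis[4-(benzyloxy)benzyl]-3-bromophenoxy}triisopropylsilane | Brc1c(Cc2ccc(OCc3ccccc3)cc2)ccc(O[Si](C(C)C)(C(C)C)C(C)C)c1Cc1ccc(OCc2ccccc2)cc1 | intermediate
10 | 5-methoxybenzene-1,3-diol (5-methoxyresorcinol) | COc1cc(O)cc(O)c1 | starting material
11 | 3-(benzyloxy)-5-methoxyphenol | COc1cc(O)cc(OCc2ccccc2)c1 | intermediate
12 | 3-(benzyloxy)-5-methoxyphenyl trifluoromethanesulfonate | COc1cc(OCc2ccccc2)cc(OS(=O)(=O)C(F)(F)F)c1 | intermediate
13 | 4,4,5,5-tetramethyl-2-vinyl-1,3,2-dioxaborolane (vinylboronic acid pinacol ester) | C=CB1OC(C)(C)C(C)(C)O1 | starting material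
14 | {2,6-bis[4-(benzyloxy)benzyl]-3-(triisopropylsilyloxy)phenyl}lithium (not isolated) | [Li]c1c(Cc2ccc(OCc3ccccc3)cc2)ccc(O[Si](C(C)C)(C(C)C)C(C)C)c1Cc1ccc(OCc2ccccc2)cc1 | intermediate
15 | lithium {2,6-bis[4-(benzyloxy)benzyl]-3-(triisopropylsilyloxy)phenyl}(vinyl)(pinacolato)borate (not isolated) | [Li+].C=C[B-]1(OC(C)(C)C(C)(C)O1)c1c(Cc2ccc(OCc3ccccc3)cc2)ccc(O[Si](C(C)C)(C(C)C)C(C)C)c1Cc1ccc(OCc2ccccc2)cc1 | intermediate
16 | racemic 2-{1-[2,6-bis[4-(benzyloxy)benzyl]-3-(triisopropylsilyloxy)phenyl]-2-[3-(benzyloxy)-5-methoxyphenyl]ethyl}-4,4,5,5-tetramethyl-1,3,2-dioxaborolane | COc1cc(OCc2ccccc2)cc(CC(B2OC(C)(C)C(C)(C)O2)c2c(Cc3ccc(OCc4ccccc4)cc3)ccc(O[Si](C(C)C)(C(C)C)C(C)C)c2Cc2ccc(OCc3ccccc3)cc2)c1 | intermediate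
17 | 2,4-bis[4-(benzyloxy)benzyl]-3-{2-[3-(benzyloxy)-5-methoxyphenyl]ethyl}phenol | COc1cc(OCc2ccccc2)cc(CCc2c(Cc3ccc(OCc4ccccc4)cc3)ccc(O)c2Cc2ccc(OCc3ccccc3)cc2)c1 | intermediate
18 | 3-[2-(3-hydroxy-5-methoxyphenyl)ethyl]-2,4-bis(4-hydroxybenzyl)phenol | COc1cc(O)cc(CCc2c(Cc3ccc(O)cc3)ccc(O)c2Cc2ccc(O)cc2)c1 | target

## Step count and risks

Total step count: 11. Longest linear sequence: 9 steps (steps 1 to 6, then 9, 10 and 11). The ring A branch (steps 7 and 8) joins at step 9.

**Step 9 (key step).**
- **What may go wrong.** The aryllithium may be quenched by proton transfer from the acidic diarylmethane CH2 groups before it reaches boron. The bulk of the 2,6-dibenzyl aryl may retard ate-complex formation or the metallate shift, so that direct Suzuki-type transfer or simple decomposition of the arylpalladium species takes over. Residual bromide may inhibit the shift.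
- **Fallback.** The same two bonds are made one at a time from the same three building blocks, setting out from 12, 13 and 9 and returning to the route at 17.
  - Suzuki vinylation of 12 with 13 (Pd(dppf)Cl2, K2CO3, dioxane/water) should give the styrene 1-(benzyloxy)-3-ethenyl-5-methoxybenzene F1.
  - Anti-Markovnikov hydroboration with 9-BBN gives the alkylborane 9-{2-[3-(benzyloxy)-5-methoxyphenyl]ethyl}-9-borabicyclo[3.3.1]nonane F2, used without isolation.
  - B-alkyl Suzuki coupling of F2 with 9 (Pd(OAc)2, SPhos, K3PO4, THF/water) gives {2,4-bis[4-(benzyloxy)benzyl]-3-{2-[3-(benzyloxy)-5-methoxyphenyl]ethyl}phenoxy}triisopropylsilane F3.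
  - TBAF in THF converts F3 into 17.

**Step 10.**
- **What may go wrong.** Cleavage of the secondary benzylic C–B bond may be sluggish. Fluoride first removes the silyl group, the resulting phenoxide makes ring B more electron-rich, and the crowded ring cannot fully stabilise developing negative charge at the benzylic carbon. Slow protodeboronation would also leave time for adventitious oxidation of the boronate.
- **Fallback.** It sets out from 16 and comes back at 18.
  - Oxidation with NaBO3·4H2O in THF/water gives racemic 1-[2,6-bis[4-(benzyloxy)benzyl]-3-(triisopropylsilyloxy)phenyl]-2-[3-(benzyloxy)-5-methoxyphenyl]ethan-1-ol F4.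
  - Syn-elimination with the Burgess reagent gives the (E)-stilbene silyl ether F5. This avoids a free benzylic cation that could cyclise onto a neighbouring benzyl arm.
  - TBAF gives the stilbene phenol 2,4-bis[4-(benzyloxy)benzyl]-3-{(E)-2-[3-(benzyloxy)-5-methoxyphenyl]ethenyl}phenol F6.
  - Hydrogenation over Pd/C reduces the alkene and removes the three benzyl groups in one operation to give 18.

**Step 5.**
- **What may go wrong.** Bromination may be uneven across the two methyl groups, with geminal dibromide at one and none at the other. Electrophilic bromination may occur at the ring position ortho to the silyloxy group. HBr may cause loss of the silyl group.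
- **Fallback.** The ring is deactivated with an acyl group for the radical step. The sequence sets out from 5 and returns at 9.
  - Pivaloyl chloride and pyridine give 3-bromo-2,4-dimethylphenyl pivalate F7.
  - NBS and AIBN give 3-bromo-2,4-bis(bromomethyl)phenyl pivalate F8.
  - Coupling with 8 under the conditions of step 6 gives 2,4-bis[4-(benzyloxy)benzyl]-3-bromophenyl pivalate F9.
  - NaOMe in MeOH frees 2,4-bis[4-(benzyloxy)benzyl]-3-bromophenol F10.
  - TIPSCl and imidazole convert F10 into 9.

**Step 6.**
- **What may go wrong.** Reductive homocoupling of the benzylic bromides, a stalled second coupling at the CH2Br flanked by bromine and the silyloxy group, slow insertion into the ring C–Br bond once excess boronic acid is present, or base-induced desilylation of the ortho-silyloxybenzyl bromide followed by quinone methide chemistry.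
- **Fallback.** The arms are built by carbonyl addition and ionic reduction, setting out from 7 and returning at 9.
  - Oxidation of 7 with N-methylmorpholine N-oxide in MeCN gives 2-bromo-4-(triisopropylsilyloxy)benzene-1,3-dicarbaldehyde F11.
  - Addition of commercial 4-(benzyloxy)phenylmagnesium bromide in THF at 0 °C gives the bis-carbinol {2-bromo-4-(triisopropylsilyloxy)-1,3-phenylene}bis{[4-(benzyloxy)phenyl]methanol} F12 as a mixture of diastereomers.
  - Et3SiH and CF3CO2H in CH2Cl2 at 0 °C reduce both diarylcarbinols to give 9.

## Further compounds

F1 | step 9 | 1-(benzyloxy)-3-ethenyl-5-methoxybenzene | C=Cc1cc(OC)cc(OCc2ccccc2)c1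
F2 | step 9 | 9-{2-[3-(benzyloxy)-5-methoxyphenyl]ethyl}-9-borabicyclo[3.3.1]nonane | COc1cc(OCc2ccccc2)cc(CCB2C3CCCC2CCC3)c1
F3 | step 9 | {2,4-bis[4-(benzyloxy)benzyl]-3-{2-[3-(benzyloxy)-5-methoxyphenyl]ethyl}phenoxy}triisopropylsilane | COc1cc(OCc2ccccc2)cc(CCc2c(Cc3ccc(OCc4ccccc4)cc3)ccc(O[Si](C(C)C)(C(C)C)C(C)C)c2Cc2ccc(OCc3ccccc3)cc2)c1
F4 | step 10 | racemic 1-[2,6-bis[4-(benzyloxy)benzyl]-3-(triisopropylsilyloxy)phenyl]-2-[3-(benzyloxy)-5-methoxyphenyl]ethan-1-ol | COc1cc(OCc2ccccc2)cc(CC(O)c2c(Cc3ccc(OCc4ccccc4)cc3)ccc(O[Si](C(C)C)(C(C)C)C(C)C)c2Cc2ccc(OCc3ccccc3)cc2)c1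
F5 | step 10 | {2,4-bis[4-(benzyloxy)benzyl]-3-{(E)-2-[3-(benzyloxy)-5-methoxyphenyl]ethenyl}phenoxy}triisopropylsilane | COc1cc(OCc2ccccc2)cc(/C=C/c2c(Cc3ccc(OCc4ccccc4)cc3)ccc(O[Si](C(C)C)(C(C)C)C(C)C)c2Cc2ccc(OCc3ccccc3)cc2)c1
F6 | step 10 | 2,4-bis[4-(benzyloxy)benzyl]-3-{(E)-2-[3-(benzyloxy)-5-methoxyphenyl]ethenyl}phenol | COc1cc(OCc2ccccc2)cc(/C=C/c2c(Cc3ccc(OCc4ccccc4)cc3)ccc(O)c2Cc2ccc(OCc3ccccc3)cc2)c1
F7 | step 5 | 3-bromo-2,4-dimethylphenyl pivalate | CC(C)(C)C(=O)Oc1ccc(C)c(Br)c1C
F8 | step 5 | 3-bromo-2,4-bis(bromomethyl)phenyl pivalate | CC(C)(C)C(=O)Oc1ccc(CBr)c(Br)c1CBr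
F9 | step 5 | 2,4-bis[4-(benzyloxy)benzyl]-3-bromophenyl pivalate | CC(C)(C)C(=O)Oc1ccc(Cc2ccc(OCc3ccccc3)cc2)c(Br)c1Cc1ccc(OCc2ccccc2)cc1
F10 | step 5 | 2,4-bis[4-(benzyloxy)benzyl]-3-bromophenol | Oc1ccc(Cc2ccc(OCc3ccccc3)cc2)c(Br)c1Cc1ccc(OCc2ccccc2)cc1
F11 | step 6 | 2-bromo-4-(triisopropylsilyloxy)benzene-1,3-dicarbaldehyde | O=Cc1ccc(O[Si](C(C)C)(C(C)C)C(C)C)c(C=O)c1Br
F12 | step 6 | {2-bromo-4-(triisopropylsilyloxy)-1,3-phenylene}bis{[4-(benzyloxy)phenyl]methanol}, mixture of diastereomers | OC(c1ccc(OCc2ccccc2)cc1)c1ccc(O[Si](C(C)C)(C(C)C)C(C)C)c(C(O)c2ccc(OCc3ccccc3)cc2)c1Br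
A1 | alternative 1 | 3-[4-(benzyloxy)benzyl]-2-{2-[3-(benzyloxy)-5-methoxyphenyl]-1-({1-[4-(benzyloxy)phenyl]prop-2-yn-1-yl}oxy)ethyl}furan, mixture of diastereomers | C#CC(OC(Cc1cc(OC)cc(OCc2ccccc2)c1)c1occc1Cc1ccc(OCc2ccccc2)cc1)c1ccc(OCc2ccccc2)cc1
A2 | alternative 1 | 7-[4-(benzyloxy)benzyl]-1-[3-(benzyloxy)-5-methoxybenzyl]-3-[4-(benzyloxy)phenyl]-1,3-dihydroisobenzofuran-4-ol, mixture of diastereomers | Oc1ccc(Cc2ccc(OCc3ccccc3)cc2)c2c1C(c1ccc(OCc3ccccc3)cc1)OC2Cc1cc(OC)cc(OCc2ccccc2)c1
A3 | alternative 2 | 1-(benzyloxy)-3-iodobenzene | Ic1cccc(OCc2ccccc2)c1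
A4 | alternative 2 | 4-(benzyloxy)benzyl chloride | ClCc1ccc(OCc2ccccc2)cc1
A5 | alternative 2 | 1-(benzyloxy)-3-ethenyl-5-methoxybenzene | C=Cc1cc(OC)cc(OCc2ccccc2)c1
A6 | alternative 2 | 1-(benzyloxy)-2,4-bis[4-(benzyloxy)benzyl]-3-{(E)-2-[3-(benzyloxy)-5-methoxyphenyl]ethenyl}benzene | COc1cc(OCc2ccccc2)cc(/C=C/c2c(Cc3ccc(OCc4ccccc4)cc3)ccc(OCc3ccccc3)c2Cc2ccc(OCc3ccccc3)cc2)c1
A7 | alternative 3 | 6-{6-[3-(benzyloxy)-2,6-bis[4-(benzyloxy)benzyl]phenyl]-2,4-dioxohexyl}-2,2-dimethyl-4H-1,3-dioxin-4-one | CC1(C)OC(=O)C=C(CC(=O)CC(=O)CCc2c(Cc3ccc(OCc4ccccc4)cc3)ccc(OCc3ccccc3)c2Cc2ccc(OCc3ccccc3)cc2)O1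
A8 | alternative 3 | 5-{2-[3-(benzyloxy)-2,6-bis[4-(benzyloxy)benzyl]phenyl]ethyl}-7-hydroxy-2,2-dimethyl-4H-benzo[d][1,3]dioxin-4-one | CC1(C)OC(=O)c2c(CCc3c(Cc4ccc(OCc5ccccc5)cc4)ccc(OCc4ccccc4)c3Cc3ccc(OCc4ccccc4)cc3)cc(O)cc2O1
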